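The vessel is closed and stirred at constant temperature. Starting material and reagent make target, and you have to choose when to stop.

| flask | starting material | reagent | remark | time |
|---|---|---|---|---|
| blue | 0.23 M | 0.23 M | run made earlier |  |
| green | 0.23 M | 0.52 M | run made earlier |  |
| violet | 0.35 M | 0.345 M | run made earlier |  |
| flask | 0.23 M | 0.345 M |  | 12 h |

- blue (time / h: target / %, starting material / %): 0.500: 27.4, 65.2; 1.00: 40.6, 49.3; 1.50: 45.2, 41.7; 3.00: 48.9, 26.0; 5.00: 47.8, 17.7; 8.00: 48.3, 12.0; 15.0: 49.4, 6.1
- green (time / h: target / %, starting material / %): 0.500: 52.7, 40.7; 1.00: 65.0, 19.0; 1.50: 67.6, 10.1; 3.00: 62.4, 0.6; 5.00: 56.1, 0; 8.00: 53.3, 0; 15.0: 51.9, 0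
- violet (time / h: target / %, starting material / %): 0.500: 36.7, 56.8; 1.33: 50.4, 34.3; 3.00: 52.6, 19.5; 6.00: 49.5, 11.4; 15.0: 48.3, 6.4

(standard deviation of a reading: 0.5 percentage points)

* time, not beyond 12 h, at which the flask holds most target
* the amount of target, in percent of the starting material charged, at that time
* earliest time at which at least nineteen twentieths of that best amount are there
* latest time at which they still are

- steps thought possible: starting material <-> other conformer; reagent + other conformer -> isomer of the product A; starting material + reagent -> target; other conformer -> decomposition product; target <-> isomer of the product B

Green shows why stopping matters: with starting material at 0 % after 5.00 h, target still falls from 56.1 % to 51.9 % at 15.0 h. So target has a way out that needs no starting material, and green's target readings rise and then fall.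

The pace of the making step is a rate constant times the amounts of both partners, so you need to know how much of each is left. Each starting material that reacts takes one reagent, whether directly to target or through the other conformer to isomer of the product A. The step to decomposition product takes none, and I leave it aside.

In the flask, the starting material charged over the reagent charged is 0.667, the charge ratio. Let a be the fraction of starting material left, other conformer counted, and b the fraction of reagent left:

b = 1 − 0.667 × (1 − a)

At a = 0, b is 33.3 %, so starting material is the limiting reagent in the flask.

Blue has a ratio of 1.00 and green 0.442. At 3.00 h, blue still reads 26.0 % starting material and green 0.6 %. Both runs were charged with as much starting material as the flask, and the flask's ratio lies between theirs, so my own reckoning puts the flask's highest target between green's highest reading, 67.6 % at 1.50 h, and blue's reading of 48.9 % at 3.00 h.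

The forecast, holding that the “total loss of starting material behaves as second order”, is narrower: 60.8 % at 2.7 h, with the window from 1.55 h to 5.2 h.

The flask gives 59.5 % at 2.23 h, and the window runs from 1.31 h to 4.33 h.

    starting material ⇌ other conformer (K = 0.0400, k = 1.30 × 10⁻⁴ s⁻¹)
    reagent + other conformer → isomer of the product A (k = 0.00110 M⁻¹ s⁻¹)
    starting material + reagent → target (k = 0.00110 M⁻¹ s⁻¹)
    other conformer → decomposition product (k = 4.40 × 10⁻⁷ s⁻¹)
    target ⇌ isomer of the product B (K = 0.840, k = 7.60 × 10⁻⁵ s⁻¹)

The flask's highest target comes earlier than the forecast said. At 12.0 h the flask, with its charge ratio of 0.667, holds 0.14 % of its starting material and 33 % of its reagent, as the balance gave. The neighbour charged with 0.14 M of reagent has a charge ratio of 1.64, above 1, so setting b to nothing leaves a at 39.0 %. At 12.0 h that neighbour has 0.55 % of its own reagent charge left and, in parts of the starting material charged, 1.52 % other conformer and 37.9 % starting material.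

All runs come from a simulation from invented constants; scatter was added.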